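**Retrosynthetic overview**

1. The C3 ester is made last from (E)-oct-2-enoic acid and an N-Boc/O-TBS amino alcohol. The piperidine ring is closed at N1–C2 by SN2 with inversion on an open-chain C2 mesylate, which gives 2-Me cis to 3-O and trans to C8.
2. That chain comes from a cis-fused octahydroquinolin-2-one: C3–O by convex-face enolate hydroxylation, the C2 methyl by MeMgBr opening of the N-Cbz lactam, the C2 carbinol by chelation-controlled reduction.
3. The cis-lactam comes from hydrogenation of the Δ4a(8a)-enamide lactam (C4a–H and C8a–H added anti to the C5 chain), itself made by NH3 annulation of a δ-keto acyl unit.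
4. Key disconnection: C5–C1′ and C4a–C4 are formed in one three-component coupling of cyclohex-2-enone, the side-chain Grignard reagent (chiral Cu catalyst sets C5) and N-acryloyloxazolidinone. The enabling feature is that in the carbocycle C4a–C5–C6–C7–C8–C8a, C5 is β and C4a is α to the nitrogen-bearing C8a, so the ring is a latent cyclohex-2-enone (C8a = C=O, C4a=C5).
5. Ring order: the carbocycle is bought as cyclohexenone; the N-ring is closed first as the lactam (step 5), opened at N1–C2 (step 10) and re-closed as the piperidine (step 13).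

Key step: step 4

Remark on the chemistry: ring atoms carry decahydroquinoline numbers throughout (N1, C2–C4, C4a, C5–C8, C8a; side chain C1′–C8′), also in monocyclic intermediates. Of the two Taniaphos enantiomers, the one that gives the (S)-configured β-carbon (C5) is assumed. TBS = tert-butyldimethylsilyl.

**Step 1**
Reactants: 1 (R)-2-propyloxirane; 2 allylmagnesium bromide
Product: 3 (4R)-oct-7-en-4-ol
Conditions: CuI (10 mol %), THF, −30 → 0 °C; aq. NH4Cl
Reagents that add atoms: none
Why: Cu-catalysed SN2 opening of the terminal epoxide at its CH2 carbon by the allyl Grignard reagent should give the homoallyl carbinol without touching the stereocentre (future C5′).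

**Step 2**
Reactants: 3 (4R)-oct-7-en-4-ol
Product: 4 tert-butyldimethyl{[(4R)-oct-7-en-4-yl]oxy}silane
Conditions: TBSCl, imidazole, DMF, rt
Reagents that add atoms: tert-butyldimethylsilyl chloride, CC(C)(C)[Si](C)(C)Cl
Why: Standard silylation of a secondary alcohol; the TBS ether should survive the organometallic, basic and hydrogenation steps and fall together with Boc at the end.

**Step 3**
Reactants: 4 tert-butyldimethyl{[(4R)-oct-7-en-4-yl]oxy}silane
Product: 6 {[(4R)-8-bromooctan-4-yl]oxy}(tert-butyl)dimethylsilane, via alkylzirconocene chloride 5 (not isolated)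
Conditions: Cp2Zr(H)Cl, CH2Cl2, rt; then NBS, 0 °C
Reagents that add atoms: N-bromosuccinimide, O=C1CCC(=O)N1Br
Why: Hydrozirconation places Zr at the terminal carbon (anti-Markovnikov), and electrophilic bromination of the C–Zr bond should give the primary bromide (hydrozirconation–halogenation).

**Step 4**
Reactants: 6 {[(4R)-8-bromooctan-4-yl]oxy}(tert-butyl)dimethylsilane; 7 cyclohex-2-en-1-one; 8 3-acryloyl-1,3-oxazolidin-2-one
Product: 11 3-{3-[(1R,2S)-2-{(5R)-5-[(tert-butyldimethylsilyl)oxy]octyl}-6-oxocyclohexyl]propanoyl}-1,3-oxazolidin-2-one (C4a/C5 trans), via Grignard reagent 9 (not isolated), via magnesium enolate 10 (not isolated)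
Conditions: Mg, Et2O, reflux; then CuCl (5 mol %), Taniaphos (6 mol %), 7, Et2O, 0 °C; then 8, THF, −40 → 0 °C; aq. NH4Cl
Reagents that add atoms: none
Why: The alkylmagnesium bromide transmetallates to the chiral Cu(I)–ferrocenyl diphosphine complex, which transfers the C1′ alkyl group to C5 of cyclohex-2-enone (Cu(III) intermediate, reductive elimination) and releases the bromomagnesium enolate 10 regiospecifically as the C4a=C8a–O enolate; this adds through C4a to the β-carbon of the Mg-chelated, hence strongly activated, N-acryloyl oxazolidinone, and the chelated imide enolate so formed should be too stabilised to add to a second acceptor. The closest known reaction type is the Cu-catalysed asymmetric conjugate addition of Grignard reagents to cyclic enones with in-flask trapping of the magnesium enolate by an electrophile (tandem conjugate addition–Michael three-component coupling). No ring is closed: the carbocycle C4a–C5–C6–C7–C8–C8a is brought in intact by the enone. C5 is set by the ligand (catalyst control), while C4a is set trans to the new C5 chain by approach of the acceptor anti to it, which is immaterial because C4a becomes sp2 in step 5. The step needs enantioface selectivity (secured by the ligand, a catalyst class established for cyclohexenone), 1,4- over 1,2-addition (secured by copper) and C4a- rather than C8-functionalisation (secured by trapping the kinetically formed enolate cold, before proton transfer).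

**Step 5**
Reactants: 11 keto imide from step 4
Product: 13 (5S)-5-{(5R)-5-[(tert-butyldimethylsilyl)oxy]octyl}-3,4,5,6,7,8-hexahydroquinolin-2(1H)-one, via keto amide 12 (not isolated)
Conditions: NH3 (7 M in MeOH), 50 °C, sealed tube; then PPTS (cat.), toluene, reflux (Dean–Stark)
Reagents that add atoms: ammonia, N
Why: Aminolysis of the activated N-acyl oxazolidinone gives the primary δ-keto amide, which should cyclodehydrate onto the C8a ketone to the tetrasubstituted enamide lactam (aza-annulation), deliberately erasing the C4a stereocentre.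

**Step 6**
Reactants: 13 enamide lactam
Product: 14 (4aS,5S,8aR)-5-{(5R)-5-[(tert-butyldimethylsilyl)oxy]octyl}octahydroquinolin-2(1H)-one
Conditions: H2 (50 bar), 10 % Pd/C, EtOAc/EtOH, 50 °C
Reagents that add atoms: none
Why: Heterogeneous syn-hydrogenation of the enamide; the C5 chain is pseudoaxial (A1,2 strain with C4H2) and blocks one face, so both hydrogens should add anti to it and set C4a and C8a together (cis fusion, H4a/H5/H8a all cis).

**Step 7**
Reactants: 14 cis-lactam
Product: 15 benzyl (4aS,5S,8aR)-5-{(5R)-5-[(tert-butyldimethylsilyl)oxy]octyl}-2-oxooctahydroquinoline-1(2H)-carboxylate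
Conditions: n-BuLi, THF, −78 °C; CbzCl, −78 → 0 °C
Reagents that add atoms: benzyl chloroformate, O=C(Cl)OCc1ccccc1
Why: N-Acylation of the lithium lactamate with a chloroformate gives the N-Cbz lactam, which activates C3–H for enolisation and the ring carbonyl for later Grignard opening.

**Step 8**
Reactants: 15 N-Cbz lactam
Product: 16 benzyl (3R,4aS,5S,8aR)-5-{(5R)-5-[(tert-butyldimethylsilyl)oxy]octyl}-3-hydroxy-2-oxooctahydroquinoline-1(2H)-carboxylate
Conditions: NaHMDS, THF, −78 °C; 2-(phenylsulfonyl)-3-phenyloxaziridine, −78 °C; AcOH quench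
Reagents that add atoms: 2-(phenylsulfonyl)-3-phenyloxaziridine, O=S(=O)(c1ccccc1)N1OC1c1ccccc1
Why: Electrophilic enolate hydroxylation by an N-sulfonyloxaziridine; with C8 held axial on the N-acyl lactam ring (A1,3 strain), the oxidant should attack the convex face anti to the carbocycle and place the C3 oxygen cis to H4a/H8a (3R).

**Step 9**
Reactants: 16 α-hydroxy lactam
Product: 17 benzyl (3R,4aS,5S,8aR)-3-(benzyloxy)-5-{(5R)-5-[(tert-butyldimethylsilyl)oxy]octyl}-2-oxooctahydroquinoline-1(2H)-carboxylate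
Conditions: benzyl 2,2,2-trichloroacetimidate, TfOH (5 mol %), CH2Cl2/cyclohexane, 0 °C → rt
Reagents that add atoms: benzyl 2,2,2-trichloroacetimidate, N=C(OCc1ccccc1)C(Cl)(Cl)Cl
Why: Acid-catalysed imidate benzylation avoids base, so the α-stereocentre and the N-acyl lactam are not endangered, and it installs the chelating ether needed in step 11.

**Step 10**
Reactants: 17 O-benzyl lactam
Product: 18 benzyl N-[(1R,2S,3S)-2-[(2R)-2-(benzyloxy)-3-oxobutyl]-3-{(5R)-5-[(tert-butyldimethylsilyl)oxy]octyl}cyclohexyl]carbamate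
Conditions: MeMgBr, THF, −78 → −40 °C; aq. NH4Cl
Reagents that add atoms: methylmagnesium bromide, C[Mg]Br
Why: Grignard addition to the ring carbonyl of an N-acyl lactam gives a chelated tetrahedral adduct that collapses on work-up to the open-chain carbamate methyl ketone (lactam ring-opening), supplying the C2 methyl without over-addition.

**Step 11**
Reactants: 18 α-benzyloxy methyl ketone
Product: 19 benzyl N-[(1R,2S,3S)-2-[(2R,3S)-2-(benzyloxy)-3-hydroxybutyl]-3-{(5R)-5-[(tert-butyldimethylsilyl)oxy]octyl}cyclohexyl]carbamate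
Conditions: Zn(BH4)2 (from ZnCl2/NaBH4), Et2O, −30 → 0 °C; aq. NH4Cl
Reagents that add atoms: none
Why: Chelation-controlled reduction: Zn bridges the ketone and benzyloxy oxygens and hydride should enter from the face of the chelate opposite the C4 chain, giving the 2,3-anti alcohol (2S).

**Step 12**
Reactants: 19 anti alcohol
Product: 20 benzyl N-[(1R,2S,3S)-2-[(2R,3S)-2-(benzyloxy)-3-(methanesulfonyloxy)butyl]-3-{(5R)-5-[(tert-butyldimethylsilyl)oxy]octyl}cyclohexyl]carbamate
Conditions: MsCl, Et3N, CH2Cl2, 0 °C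
Reagents that add atoms: methanesulfonyl chloride, CS(=O)(=O)Cl
Why: Sulfonylation of the secondary alcohol with retention turns C2 into an SN2 electrophile; the carbamate N–H should not react.

**Step 13**
Reactants: 20 mesylate
Product: 23 (2R,3R,4aS,5S,8aR)-5-{(5R)-5-[(tert-butyldimethylsilyl)oxy]octyl}-2-methyldecahydroquinolin-3-ol, via amino mesylate 21 (not isolated), via O-benzyl piperidine 22 (not isolated)
Conditions: H2 (1 atm), 10 % Pd/C, EtOAc/EtOH, rt → 40 °C; then Pd(OH)2/C, H2 (4 bar); aq. NaHCO3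
Reagents that add atoms: none
Why: Cbz hydrogenolysis frees the C8a amine, which should displace the secondary mesylate by 6-exo-tet SN2 with inversion (2S → 2R), closing the piperidine with 2-Me cis to 3-O and trans to C8; the benzyl ether is then hydrogenolysed in the same flask.

**Step 14**
Reactants: 23 amino alcohol
Product: 24 tert-butyl (2R,3R,4aS,5S,8aR)-5-{(5R)-5-[(tert-butyldimethylsilyl)oxy]octyl}-3-hydroxy-2-methyloctahydroquinoline-1(2H)-carboxylate
Conditions: Boc2O, Et3N, MeOH, 50 °C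
Reagents that add atoms: di-tert-butyl dicarbonate, CC(C)(C)OC(=O)OC(=O)OC(C)(C)C
Why: Carbamoylation of the amine (without DMAP the alcohol should stay free) masks nitrogen so that only the C3 hydroxyl is acylated in the next step.

**Step 15**
Reactants: 24 N-Boc amino alcohol; 25 (E)-oct-2-enoic acid
Product: 26 tert-butyl (2R,3R,4aS,5S,8aR)-5-{(5R)-5-[(tert-butyldimethylsilyl)oxy]octyl}-2-methyl-3-{[(2E)-oct-2-enoyl]oxy}octahydroquinoline-1(2H)-carboxylate
Conditions: DCC, DMAP (cat.), CH2Cl2, 0 °C → rt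
Reagents that add atoms: none
Why: Steglich esterification of the only free hydroxyl (equatorial at C3 in the N-Boc chair with axial 2-Me) with retention at C3; the E-enoate geometry should be preserved under these mild conditions.

**Step 16**
Reactants: 26 protected ester
Product: 27 (2R,3R,4aS,5S,8aR)-5-[(5R)-5-hydroxyoctyl]-2-methyldecahydroquinolin-3-yl (2E)-oct-2-enoate (target)
Conditions: TFA/CH2Cl2 (1:1), 0 °C → rt; then H2O (10 vol %), rt; aq. NaHCO3
Reagents that add atoms: none
Why: Acidolysis removes the Boc group and the secondary TBS ether in one operation, while the conjugated ester and all stereocentres should be inert to acid.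

**Compound list**

1 | (R)-2-propyloxirane | CCC[C@@H]1CO1 | starting material
2 | allylmagnesium bromide | C=CC[Mg]Br | starting material
3 | (4R)-oct-7-en-4-ol | CCC[C@@H](O)CCC=C | intermediate
4 | tert-butyldimethyl{[(4R)-oct-7-en-4-yl]oxy}silane | CCC[C@@H](O[Si](C)(C)C(C)(C)C)CCC=C | intermediate
5 | chloridobis(cyclopentadienyl){(5R)-5-[(tert-butyldimethylsilyl)oxy]octyl}zirconium (Cp drawn σ-bonded) | CCC[C@@H](O[Si](C)(C)C(C)(C)C)CCCC[Zr](Cl)(C1C=CC=C1)C1C=CC=C1 | intermediate (not isolated)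
6 | {[(4R)-8-bromooctan-4-yl]oxy}(tert-butyl)dimethylsilane | CCC[C@@H](O[Si](C)(C)C(C)(C)C)CCCCBr | intermediate
7 | cyclohex-2-en-1-one | O=C1C=CCCC1 | starting material
8 | 3-acryloyl-1,3-oxazolidin-2-one | C=CC(=O)N1CCOC1=O | starting material
9 | {(5R)-5-[(tert-butyldimethylsilyl)oxy]octyl}magnesium bromide | CCC[C@@H](O[Si](C)(C)C(C)(C)C)CCCC[Mg]Br | intermediate (not isolated)
10 | bromomagnesium enolate of (3S)-3-{(5R)-5-(TBSO)octyl}cyclohexanone (C4a=C8a–OMgBr) | Br[Mg]OC1=C[C@@H](CCCC[C@H](O[Si](C)(C)C(C)(C)C)CCC)CCC1 | intermediate (not isolated)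
11 | 3-{3-[(1R,2S)-2-{(5R)-5-(TBSO)octyl}-6-oxocyclohexyl]propanoyl}-1,3-oxazolidin-2-one | O=C1CCC[C@H](CCCC[C@H](O[Si](C)(C)C(C)(C)C)CCC)[C@H]1CCC(=O)N1CCOC1=O | intermediate
12 | 3-[(1R,2S)-2-{(5R)-5-(TBSO)octyl}-6-oxocyclohexyl]propanamide | O=C1CCC[C@H](CCCC[C@H](O[Si](C)(C)C(C)(C)C)CCC)[C@H]1CCC(N)=O | intermediate (not isolated)
13 | (5S)-5-{(5R)-5-(TBSO)octyl}-3,4,5,6,7,8-hexahydroquinolin-2(1H)-one | O=C1CCC2=C(CCC[C@@H]2CCCC[C@H](O[Si](C)(C)C(C)(C)C)CCC)N1 | intermediate
14 | (4aS,5S,8aR)-5-{(5R)-5-(TBSO)octyl}octahydroquinolin-2(1H)-one | O=C1CC[C@H]2[C@@H](CCCC[C@H](O[Si](C)(C)C(C)(C)C)CCC)CCC[C@H]2N1 | intermediate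
15 | benzyl (4aS,5S,8aR)-5-{(5R)-5-(TBSO)octyl}-2-oxooctahydroquinoline-1(2H)-carboxylate | O=C1CC[C@H]2[C@@H](CCCC[C@H](O[Si](C)(C)C(C)(C)C)CCC)CCC[C@H]2N1C(=O)OCc1ccccc1 | intermediate
16 | benzyl (3R,4aS,5S,8aR)-3-hydroxy-5-{(5R)-5-(TBSO)octyl}-2-oxooctahydroquinoline-1(2H)-carboxylate | O=C1[C@H](O)C[C@H]2[C@@H](CCCC[C@H](O[Si](C)(C)C(C)(C)C)CCC)CCC[C@H]2N1C(=O)OCc1ccccc1 | intermediate
17 | benzyl (3R,4aS,5S,8aR)-3-(benzyloxy)-5-{(5R)-5-(TBSO)octyl}-2-oxooctahydroquinoline-1(2H)-carboxylate | O=C1[C@H](OCc3ccccc3)C[C@H]2[C@@H](CCCC[C@H](O[Si](C)(C)C(C)(C)C)CCC)CCC[C@H]2N1C(=O)OCc1ccccc1 | intermediate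
18 | benzyl N-[(1R,2S,3S)-2-[(2R)-2-(benzyloxy)-3-oxobutyl]-3-{(5R)-5-(TBSO)octyl}cyclohexyl]carbamate | CC(=O)[C@H](OCc1ccccc1)C[C@H]1[C@@H](CCCC[C@H](O[Si](C)(C)C(C)(C)C)CCC)CCC[C@H]1NC(=O)OCc1ccccc1 | intermediate
19 | benzyl N-[(1R,2S,3S)-2-[(2R,3S)-2-(benzyloxy)-3-hydroxybutyl]-3-{(5R)-5-(TBSO)octyl}cyclohexyl]carbamate | C[C@H](O)[C@H](OCc1ccccc1)C[C@H]1[C@@H](CCCC[C@H](O[Si](C)(C)C(C)(C)C)CCC)CCC[C@H]1NC(=O)OCc1ccccc1 | intermediate
20 | benzyl N-[(1R,2S,3S)-2-[(2R,3S)-2-(benzyloxy)-3-(methanesulfonyloxy)butyl]-3-{(5R)-5-(TBSO)octyl}cyclohexyl]carbamate | C[C@H](OS(C)(=O)=O)[C@H](OCc1ccccc1)C[C@H]1[C@@H](CCCC[C@H](O[Si](C)(C)C(C)(C)C)CCC)CCC[C@H]1NC(=O)OCc1ccccc1 | intermediate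
21 | (2S,3R)-4-[(1S,2R,6S)-2-amino-6-{(5R)-5-(TBSO)octyl}cyclohexyl]-3-(benzyloxy)butan-2-yl methanesulfonate | C[C@H](OS(C)(=O)=O)[C@H](OCc1ccccc1)C[C@H]1[C@@H](CCCC[C@H](O[Si](C)(C)C(C)(C)C)CCC)CCC[C@H]1N | intermediate (not isolated)
22 | (2R,3R,4aS,5S,8aR)-3-(benzyloxy)-5-{(5R)-5-(TBSO)octyl}-2-methyldecahydroquinoline | c1ccccc1CO[C@@H]1C[C@H]2[C@@H](CCCC[C@H](O[Si](C)(C)C(C)(C)C)CCC)CCC[C@H]2N[C@@H]1C | intermediate (not isolated)
23 | (2R,3R,4aS,5S,8aR)-5-{(5R)-5-(TBSO)octyl}-2-methyldecahydroquinolin-3-ol | O[C@@H]1C[C@H]2[C@@H](CCCC[C@H](O[Si](C)(C)C(C)(C)C)CCC)CCC[C@H]2N[C@@H]1C | intermediate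
24 | tert-butyl (2R,3R,4aS,5S,8aR)-3-hydroxy-5-{(5R)-5-(TBSO)octyl}-2-methyloctahydroquinoline-1(2H)-carboxylate | O[C@@H]1C[C@H]2[C@@H](CCCC[C@H](O[Si](C)(C)C(C)(C)C)CCC)CCC[C@H]2N(C(=O)OC(C)(C)C)[C@@H]1C | intermediate
25 | (E)-oct-2-enoic acid | CCCCC/C=C/C(=O)O | starting material
26 | tert-butyl (2R,3R,4aS,5S,8aR)-5-{(5R)-5-(TBSO)octyl}-2-methyl-3-{[(2E)-oct-2-enoyl]oxy}octahydroquinoline-1(2H)-carboxylate | CCCCC/C=C/C(=O)O[C@@H]1C[C@H]2[C@@H](CCCC[C@H](O[Si](C)(C)C(C)(C)C)CCC)CCC[C@H]2N(C(=O)OC(C)(C)C)[C@@H]1C | intermediate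
27 | (2R,3R,4aS,5S,8aR)-5-[(5R)-5-hydroxyoctyl]-2-methyldecahydroquinolin-3-yl (2E)-oct-2-enoate | CCCCC/C=C/C(=O)O[C@@H]1C[C@H]2[C@@H](CCCC[C@H](O)CCC)CCC[C@H]2N[C@@H]1C | target

**Totals**

Total step count: 16. Longest linear sequence: 16 steps (1 → 27).

**Steps most likely to fail**

Step 4. The magnesium enolate may transfer a proton, add sluggishly, or add a second acceptor instead of giving clean mono-Michael addition at C4a. Fallback: setting out from 6 and 7, the enolate 10 is generated as in step 4 and trapped with allyl iodide/DMPU to give the trans allyl ketone F1. BH3·SMe2 followed by NaOH/H2O2 should then give the diol F2, and TEMPO/PhI(OAc)2 in aqueous MeCN should oxidise both alcohols to the keto acid F3. Heating F3 with NH4OAc in toluene (Dean–Stark) closes the enamide lactam, so the route is rejoined at 13.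

Step 6. The double bond may migrate on the catalyst before hydrogen is added, or the two faces may be poorly discriminated, which would give trans-fused or C4a/C8a-epimeric lactams. Fallback: setting out from 13, DDQ in dioxane should dehydrogenate the ring to the aromatic pyridone F4. Hydrogenation of F4 over Rh/Al2O3 (H2, 60 bar) adds all four hydrogens to one face of the flat heteroarene without an isomerisable alkene intermediate, anti to the pseudoaxial C5 chain, and comes back to the route at 14.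

Step 8. The oxidant may approach the concave face of the conformationally mobile cis-fused lactam, so that oxygen is delivered with reversed or poor facial selectivity. Fallback: setting out from 15, the (3S)-alcohol F5 formed by such attack is inverted by a Mitsunobu reaction with chloroacetic acid (PPh3, DIAD) to the (3R)-chloroacetate F6. Removal of the chloroacetyl group with thiourea/NaHCO3 in EtOH, which spares the N-Cbz lactam, comes back to the route at 16.

**Further compounds**

F1 | step 4 | (2R,3S)-3-{(5R)-5-(TBSO)octyl}-2-(prop-2-en-1-yl)cyclohexan-1-one | O=C1CCC[C@H](CCCC[C@H](O[Si](C)(C)C(C)(C)C)CCC)[C@H]1CC=C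
F2 | step 4 | (2R,3S)-3-{(5R)-5-(TBSO)octyl}-2-(3-hydroxypropyl)cyclohexan-1-ol (mixture at C1) | OC1CCC[C@H](CCCC[C@H](O[Si](C)(C)C(C)(C)C)CCC)[C@H]1CCCO
F3 | step 4 | 3-[(1R,2S)-2-{(5R)-5-(TBSO)octyl}-6-oxocyclohexyl]propanoic acid | O=C1CCC[C@H](CCCC[C@H](O[Si](C)(C)C(C)(C)C)CCC)[C@H]1CCC(=O)O
F4 | step 6 | (5S)-5-{(5R)-5-(TBSO)octyl}-5,6,7,8-tetrahydroquinolin-2(1H)-one | O=c1ccc2c([nH]1)CCC[C@@H]2CCCC[C@H](O[Si](C)(C)C(C)(C)C)CCC
F5 | step 8 | benzyl (3S,4aS,5S,8aR)-3-hydroxy-5-{(5R)-5-(TBSO)octyl}-2-oxooctahydroquinoline-1(2H)-carboxylate | O=C1[C@@H](O)C[C@H]2[C@@H](CCCC[C@H](O[Si](C)(C)C(C)(C)C)CCC)CCC[C@H]2N1C(=O)OCc1ccccc1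
F6 | step 8 | benzyl (3R,4aS,5S,8aR)-3-[(chloroacetyl)oxy]-5-{(5R)-5-(TBSO)octyl}-2-oxooctahydroquinoline-1(2H)-carboxylate | O=C1[C@H](OC(=O)CCl)C[C@H]2[C@@H](CCCC[C@H](O[Si](C)(C)C(C)(C)C)CCC)CCC[C@H]2N1C(=O)OCc1ccccc1
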